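## The problem

Target 21 is a linear trimer of three epigallocatechin units. C4 of the top unit is bonded to C8 of the middle unit, C4 of the middle unit to C8 of the bottom unit, and only the middle unit carries a gallate on O3. It has eight stereocentres: C2, C3 and C4 of the top and middle units and C2 and C3 of the bottom unit. All three units are 2,3-cis, and both C4 aryl groups are trans to the neighbouring C3 oxygen (4β). The C2/C3 pairs of the outer units can be taken from (−)-epigallocatechin, and C4 of the top unit can be set from C3 of the same ring. The three centres of the middle unit have no such neighbour if its ring is newly made, so they must come from alkene geometry, the mode of approach and the chirality of the top unit. The two interflavan bonds ionise under acid, the pyrogallol and phloroglucinol rings oxidise under base in air, C2 of a free-phenol flavan epimerises under base, and the gallate is a base-labile ester. All phenols are therefore carried as benzyl ethers and released last under neutral hydrogenolysis. In the usual chain assembly the middle unit must be a nucleophile at C8 and an electrophile at C4, with C6 competing and oligomers forming. The feature that avoids this is the middle pyran ring (O1, C2, C3, C4, C4a, C8a). Its O1–C8a–C4a edge is a phenol with one free ortho carbon on a ring that can already carry the top unit at C8. Its C4 is bonded to C8 of the bottom unit and can come from an aldehyde there, and C2–C3 is a cis-disubstituted two-carbon unit with the aryl group on C2.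

## Retrosynthesis

21 to 20. The twenty O–benzyl bonds and the C6–Br bond of the middle unit are cut. Benzyl is preferred to silyl or acyl protection because it alone leaves under neutral reductive conditions that spare the gallate and the interflavan bonds, and the bromine is lost in the same operation. Precursor 20 is no smaller, but it is inert to air, base and chromatography. The forward reaction must cleave all twenty ethers and the aryl bromide without acid building up.

20 to 18 and 19. The ester C–O bond at C3 of the middle unit is cut. Carrying the galloyl group through ring formation is the neighbouring option, but an acyloxy alkene would reverse the polarity of the two-carbon partner. The cut removes a quarter of the benzyl groups and gives acid 19, which is bought. The forward reaction is acylation of a hindered axial secondary alcohol.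

18 to 17. The C3–O bond is traced back to a C3–B bond. Oxygen cannot sit on the alkene carbon during ring formation, since a lone pair there would make the aryl-bearing carbon the nucleophilic one. Boron has no lone pair and is later exchanged for oxygen with retention. The precursor is of the same size. The forward reaction must oxidise a crowded secondary boronate without opening the ring.

17 to 7, 10 and 13, with 14 as template. C4–C4a, C3–C4 and O1–C2 of the middle pyran are cut. The neighbouring cuts are the two interflavan bonds between intact flavans, which make the middle unit both donor and acceptor under acid and leave C6 to compete. Here neither interflavan bond is formed between two flavans: phenol 7 already holds the top unit on C8 and aldehyde 10 already holds the future C4 on C8 of the bottom unit. One ring, three bonds and three stereocentres are removed at once, and the molecule falls into three pieces of comparable size. The forward reaction must be ortho-selective on 7, place boron on C3 and aryl on C2, and give the 2,3-cis-3,4-trans isomer on the β face.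

7 to 4 and 6; 6 to 5. The bond from C4 of the top unit to the phenol ring is cut. Arylation with unbrominated 5 would give ortho and para isomers, so the para carbon is blocked with bromine in 6. The bromine is kept as a cap on C6 of the future middle ring. The precursors are a flavan and a simple phenol. The forward reaction must give C-alkylation trans to the C3 oxygen.

4 to 3, 3 to 2, 2 to 1. The C4–O bond and six O–benzyl bonds are cut. Oxidation at C4 is the standard way to make a flavan an electrophile, and 1 supplies C2 and C3 of the top unit. The forward reactions are two benzylations and a benzylic oxidation that touch no stereocentre.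

10 to 8, 8 to 3. The C8–CHO bond is cut, then the C8–Br bond. Direct formylation would leave C6 against C8 open, whereas bromination of benzylated flavans is reliably C8-selective. Compound 3 is shared with the top-unit branch. The forward reactions are bromination and halogen–metal exchange with formylation.

13 to 12, 12 to 11. The C–B bond and one alkyne carbon are cut. A boron-Wittig olefination of 11 would give the E isomer, so the Z geometry is taken from a trans-hydroboration of alkyne 12. The forward reactions are a one-carbon homologation and a Z-selective hydroboration.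

## Roads not taken

Alternative 1: The phloroglucinol ring of the middle unit is grown on the top unit, so the cut runs through three bonds of that benzene ring.
- Forward step: siloxyalkyne A2 (the top unit with a triisopropylsiloxyethynyl group on C4β) is heated with 3-benzyloxycyclobutenone A3. The vinylketene from A3 adds the alkyne, the adduct reopens and closes by 6π electrocyclisation to phenol A1.
- Merits: the mechanism fixes where the free hydroxyl sits, so there is no ortho/para question and no blocking group. In this it is better than steps 4 and 5 of the chosen plan.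
- Weak points: A1 is only a differently protected stand-in for 7. The middle pyran, the second interflavan bond and three stereocentres remain, and the most direct way on from A1 is the quinone methide step of the chosen plan.
- Cost: A2 needs a C4 alkynylation of 4 and conversion of the alkyne into an acid-sensitive ynol silyl ether at a carbon that ionises easily. A3 has to be made. The silyl ether on O7 of the middle ring needs a fluoride step, since hydrogenolysis does not remove it.
- Comparison: the chosen plan sets against the better regiocontrol a two-step access to 7 from cheap 5, with a bromine that later protects C6. Alternative 1 adds about four steps and leaves the main risk where it is.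

Alternative 2: The cut is O1–C2 of the bottom unit.
- Forward step: Rh2(OAc)4 turns α-aryl-α-diazoketone A5 into a carbene that inserts into the neighbouring phenolic O–H bond and closes the bottom pyran as flavan-3-one A4.
- Merits: this ring closure is well established and mild. In this respect it is safer than step 10, which has no direct precedent.
- Weak points: the cut is peripheral. It closes a ring that 1 supplies with both stereocentres, and A5 must already contain both interflavan bonds, the middle pyran and its gallate.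
- Stereocontrol: insertion runs through an ylide or enol, so C2 of the bottom unit is set by protonation with no control from the remote centres. The 3-ketone then needs a cis-selective reduction with LiBH(s-Bu)3 beside the gallate ester.
- Comparison: the chosen plan sets against the safer ring closure the use of the chiral pool for both outer units and a key step that builds the hardest ring. Alternative 2 is linear and leaves that ring unaddressed.

Alternative 3: The cut is C4–C4a of the top unit.
- Forward step: acid ionises the C4 carbinol of A7, which is benzylic to ring A of the middle unit. One of the two equivalent ortho carbons of its 3,5-dibenzyloxyphenyl ether attacks and closes the top pyran, giving A6.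
- Merits: intramolecular Friedel–Crafts closure is known chemistry, the symmetric nucleophilic ring excludes regioisomers, and no bromine is needed. On these points it is as good as or better than step 5.
- Weak points: A7 already contains the middle pyran and the bond to the bottom unit, so the central problem is again left open. The acid that ionises the carbinol can also ionise the existing C4–C8 bond to the bottom unit.
- Stereocontrol and length: C4 of the top unit is set from an open-chain cation with only C3 to guide it. C2 and C3 of the top unit must be made by asymmetric synthesis instead of coming from 1. The silyl ether still has to be exchanged for the gallate.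
- Comparison: the chosen plan sets against the cleaner regiochemistry a top unit whose three centres come from 1 and a well-precedented trans arylation, and it makes the middle ring in the same step that joins the bottom unit.

Key step: step 10

Remark on the chemistry: α and β refer to the usual flavan drawing (ring A left, O1 at the top), in which the 2-aryl group of 1 is α.
Remark on the chemistry: 1, 5, 11, 14 and 19 are taken as commercial.

Step 1
Reactants: 1 (−)-epigallocatechin
Product: 2 5,7,3',4',5'-penta-O-benzyl-(−)-epigallocatechin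
Conditions: BnBr (5.5 equiv), K2CO3, DMF, 0 °C → rt, argon
Reagents that add atoms: benzyl bromide, BrCc1ccccc1
Why: Williamson etherification; carbonate deprotonates only the five phenols, so the C3 hydroxyl stays free, and cold oxygen-free conditions hold back C-benzylation, oxidation of the pyrogallol ring and C2 epimerisation.

Step 2
Reactants: 2 5,7,3',4',5'-penta-O-benzyl-(−)-epigallocatechin
Product: 3 3,5,7,3',4',5'-hexa-O-benzyl-(−)-epigallocatechin
Conditions: NaH, BnBr, n-Bu4NI (cat.), DMF, 0 °C → rt
Reagents that add atoms: benzyl bromide, BrCc1ccccc1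
Why: Williamson etherification of the axial secondary alkoxide; with every phenol capped the ring-opening path to C2 epimerisation is closed, so 2R,3R is kept.

Step 3
Reactants: 3 3,5,7,3',4',5'-hexa-O-benzyl-(−)-epigallocatechin
Product: 4 4β-(2-ethoxyethoxy)-3,5,7,3',4',5'-hexa-O-benzyl-epigallocatechin
Conditions: DDQ (2 equiv), EtOCH2CH2OH (5 equiv), CH2Cl2, rt
Reagents that add atoms: 2-ethoxyethanol, CCOCCO
Why: Benzylic oxidation by hydride abstraction; C4 is the only C–H whose cation is stabilised by the 5,7-dioxygenated ring A, and the alcohol adds anti to the C3 benzyloxy group. The C4 configuration is lost again on ionisation in step 5.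

Step 4
Reactants: 5 3,5-bis(benzyloxy)phenol
Product: 6 4-bromo-3,5-bis(benzyloxy)phenol
Conditions: NBS (1.0 equiv), CH2Cl2, −78 → 0 °C
Reagents that add atoms: N-bromosuccinimide, O=C1CCC(=O)N1Br
Why: Electrophilic aromatic bromination; the carbon para to the hydroxyl should be the preferred site at low temperature, and any 2-bromo isomer is removed by chromatography.

Step 5
Reactants: 4 4β-(2-ethoxyethoxy)-3,5,7,3',4',5'-hexa-O-benzyl-epigallocatechin, 6 4-bromo-3,5-bis(benzyloxy)phenol
Product: 7 4β-[2,4-bis(benzyloxy)-3-bromo-6-hydroxyphenyl]-3,5,7,3',4',5'-hexa-O-benzyl-epigallocatechin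
Conditions: 6 (3 equiv), TMSOTf (0.3 equiv), CH2Cl2, −78 → −30 °C
Reagents that add atoms: none
Why: Friedel–Crafts alkylation by the C4 benzylic cation released from the ether; bromine blocks the para carbon and the two ortho carbons are equivalent, so one regioisomer results. Attack anti to the axial C3 benzyloxy group gives the 3,4-trans (4β) product, as is the rule for 2,3-cis flavan electrophiles; excess 6 suppresses double alkylation and any O-aryl ether re-ionises.

Step 6
Reactants: 3 3,5,7,3',4',5'-hexa-O-benzyl-(−)-epigallocatechin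
Product: 8 8-bromo-3,5,7,3',4',5'-hexa-O-benzyl-epigallocatechin
Conditions: NBS (1.05 equiv), CH2Cl2, −78 °C → rt
Reagents that add atoms: N-bromosuccinimide, O=C1CCC(=O)N1Br
Why: Electrophilic aromatic bromination; ring A is far more nucleophilic than the tribenzyloxyphenyl ring, and C8 is favoured over C6, which lies between two benzyloxy groups.

Step 7
Reactants: 8 8-bromo-3,5,7,3',4',5'-hexa-O-benzyl-epigallocatechin
Product: 10 3,5,7,3',4',5'-hexa-O-benzyl-epigallocatechin-8-carbaldehyde, via 8-lithio-hexa-O-benzyl-epigallocatechin 9 (not isolated)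
Conditions: n-BuLi (1.1 equiv), THF, −78 °C; DMF (3 equiv), −78 → 0 °C; H2O
Reagents that add atoms: N,N-dimethylformamide, CN(C)C=O (n-butyllithium, [Li]CCCC, supplies the lithium of 9)
Why: Bromine–lithium exchange at −78 °C is faster than deprotonation of a benzyl ether; the aryllithium adds to DMF and the hemiaminal salt gives the aldehyde on hydrolysis (Bouveault formylation).

Step 8
Reactants: 11 3,4,5-tris(benzyloxy)benzaldehyde
Product: 12 1,2,3-tris(benzyloxy)-5-ethynylbenzene
Conditions: MeC(O)C(N2)P(O)(OMe)2 (1.3 equiv), K2CO3 (2 equiv), MeOH/THF, 0 °C → rt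
Reagents that add atoms: dimethyl (1-diazo-2-oxopropyl)phosphonate, CC(=O)C(=[N+]=[N-])P(=O)(OC)OC
Why: Seyferth–Gilbert homologation in its Ohira–Bestmann form; olefination gives a diazoalkene that loses nitrogen, and a 1,2-hydrogen shift of the carbene gives the terminal alkyne. The aldehyde cannot enolise.

Step 9
Reactants: 12 1,2,3-tris(benzyloxy)-5-ethynylbenzene
Product: 13 2-[(Z)-2-[3,4,5-tris(benzyloxy)phenyl]ethenyl]-4,4,5,5-tetramethyl-1,3,2-dioxaborolane
Conditions: HBpin (1.0 equiv; 12 in 1.2 equiv), [RhCl(cod)]2 (1.5 mol %), P(i-Pr)3 (6 mol %), Et3N, cyclohexane, rt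
Reagents that add atoms: pinacolborane, [H]B1OC(C)(C)C(C)(C)O1
Why: Rhodium-catalysed trans-hydroboration of a terminal alkyne; the alkyne hydrogen shifts to the internal carbon in a rhodium vinylidene, and boron and hydride are then delivered to the terminal carbon so that boron ends cis to the aryl group.

Step 10
Reactants: 7 4β-[2,4-bis(benzyloxy)-3-bromo-6-hydroxyphenyl]-3,5,7,3',4',5'-hexa-O-benzyl-epigallocatechin, 10 3,5,7,3',4',5'-hexa-O-benzyl-epigallocatechin-8-carbaldehyde, 13 2-[(Z)-2-[3,4,5-tris(benzyloxy)phenyl]ethenyl]-4,4,5,5-tetramethyl-1,3,2-dioxaborolane, 14 phenylboronic acid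
Product: 17 benzylated C6-bromo trimer carrying pinacolboryl at C3α of the middle unit (2-aryl α; 4-aryl β), via benzodioxaborin 15 (not isolated), via o-quinone methide 16 (not isolated)
Conditions: 14 (1.1 equiv), EtCO2H (0.2 equiv), 4 Å MS, PhMe, 80 °C; then 13 (3 equiv), 110 °C
Reagents that add atoms: none
Why: Proposed new method: phenylboronic acid 14 joins phenol 7 and aldehyde 10 as an aryloxyboron species that delivers the carbonyl carbon to C4a, the only free carbon ortho to the hydroxyl, forming the C4–C4a bond and benzodioxaborin 15; on heating, 15 sheds PhBO (collected as the boroxine) and leaves o-quinone methide 16, whose E and Z forms interconvert through the zwitterion. Quinone methide 16 then reacts as an electron-poor 1-oxadiene with the Z alkene of 13 in an inverse-demand hetero-Diels–Alder reaction, a [4+2] closure of the six-membered pyran that is concerted but asynchronous, C3–C4 forming ahead of O1–C2. The closest known reaction type is the boronic-acid-templated three-component chroman synthesis from a phenol, an aldehyde and a styrene, together with Diels–Alder reactions of alkenylboronic esters as 2π partners; an alkenylboronate on an o-quinone methide is the untested part. Regiochemistry: the methide carbon bonds to the boron-bearing carbon because the positive charge then develops benzylic to the tribenzyloxyphenyl ring, and boron, unlike an enol oxygen, has no lone pair to reverse this. C2 and C3: suprafacial addition to the Z alkene fixes aryl and boron cis. C4: the E methide is taken in the exo mode, in which only the two alkene hydrogens lie under the crowded diene and aryl and boryl stay clear of the C5 benzyloxy group and of the top unit, which puts the bottom unit trans to boron. Absolute sense: C4 of the top unit stands next to O1, and in either rotamer about its bond to C8 the α face beside O1 is the more crowded one (covered by the C5 benzyloxy group of the top unit's ring A when the C4 hydrogen points to O1, and by C2 and C3 of the top pyran with its axial C2 hydrogen when it points to C7), so the alkene should add to the β face and give the 2-aryl α, 3-boryl α, 4-aryl β isomer. The step also needs chemoselectivity against transfer of the alkenyl group from boron to the methide carbon and against Friedel–Crafts capture of 16 by another electron-rich ring; the weakly Lewis-acidic pinacol ester, the absence of strong acid, the bromine on C6 and the excess of 13 are there to secure it.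

Step 11
Reactants: 17 benzylated C6-bromo trimer carrying pinacolboryl at C3α of the middle unit
Product: 18 benzylated C6-bromo trimer with free 3α-hydroxyl on the middle unit
Conditions: NaBO3·4H2O (5 equiv), THF/H2O (1:1), rt
Reagents that add atoms: sodium perborate tetrahydrate, written as the monomer [Na+].[O-]OB=O.O.O.O.O
Why: Oxidation of the C–B bond by 1,2-shift of carbon from boron to peroxide oxygen, which goes with retention, so the α boryl group becomes the α hydroxyl (2,3-cis, 3,4-trans). Perborate is mild enough to leave benzyl ethers and the aryl bromide alone.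

Step 12
Reactants: 18 benzylated C6-bromo trimer with free 3α-hydroxyl on the middle unit, 19 3,4,5-tris(benzyloxy)benzoic acid
Product: 20 benzylated C6-bromo trimer 3-O-[3,4,5-tris(benzyloxy)benzoate]
Conditions: DCC, DMAP (cat.), CH2Cl2, rt
Reagents that add atoms: none
Why: Steglich esterification; acyl transfer through the N-acylpyridinium ion reaches the hindered axial hydroxyl, and reaction at oxygen leaves C3 untouched.

Step 13
Reactants: 20 benzylated C6-bromo trimer 3-O-[3,4,5-tris(benzyloxy)benzoate]
Product: 21 epigallocatechin-(4β→8)-epigallocatechin 3-O-gallate-(4β→8)-epigallocatechin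
Conditions: H2 (1 atm), Pd(OH)2/C, NaOAc (1.2 equiv), THF/MeOH/H2O, rt
Reagents that add atoms: none
Why: Hydrogenolysis of the twenty benzyl ethers and hydrodebromination of the aryl bromide in one operation over Pd(OH)2 on carbon; the acetate takes up the hydrogen bromide, so the two interflavan bonds, the gallate and all eight stereocentres should be spared.

## Compound list

1 | (−)-epigallocatechin, (2R,3R)-2-(3,4,5-trihydroxyphenyl)chromane-3,5,7-triol | Oc1cc(O)c2c(c1)O[C@H](c1cc(O)c(O)c(O)c1)[C@H](O)C2 | starting material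
2 | 5,7,3',4',5'-penta-O-benzyl-(−)-epigallocatechin (2R,3R; free 3-OH) | c1c(OCc9ccccc9)cc(OCc9ccccc9)c2c1O[C@H](c1cc(OCc9ccccc9)c(OCc9ccccc9)c(OCc9ccccc9)c1)[C@H](O)C2 | intermediate
3 | 3,5,7,3',4',5'-hexa-O-benzyl-(−)-epigallocatechin (2R,3R) | c1c(OCc9ccccc9)cc(OCc9ccccc9)c2c1O[C@H](c1cc(OCc9ccccc9)c(OCc9ccccc9)c(OCc9ccccc9)c1)[C@H](OCc9ccccc9)C2 | intermediate
4 | 4β-(2-ethoxyethoxy)-3,5,7,3',4',5'-hexa-O-benzyl-epigallocatechin (C2, C3 as in 1; 4-O trans to 3-O) | CCOCCO[C@H]3c4c(OCc9ccccc9)cc(OCc9ccccc9)cc4O[C@H](c4cc(OCc9ccccc9)c(OCc9ccccc9)c(OCc9ccccc9)c4)[C@@H]3OCc9ccccc9 | intermediate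
5 | 3,5-bis(benzyloxy)phenol | Oc1cc(OCc2ccccc2)cc(OCc2ccccc2)c1 | starting material
6 | 4-bromo-3,5-bis(benzyloxy)phenol | Oc1cc(OCc2ccccc2)c(Br)c(OCc2ccccc2)c1 | intermediate
7 | 4β-[2,4-bis(benzyloxy)-3-bromo-6-hydroxyphenyl]-3,5,7,3',4',5'-hexa-O-benzyl-epigallocatechin (top-unit phenol; 4-aryl trans to 3-O) | Oc1cc(OCc9ccccc9)c(Br)c(OCc9ccccc9)c1[C@H]3c4c(OCc9ccccc9)cc(OCc9ccccc9)cc4O[C@H](c4cc(OCc9ccccc9)c(OCc9ccccc9)c(OCc9ccccc9)c4)[C@@H]3OCc9ccccc9 | intermediate
8 | 8-bromo-3,5,7,3',4',5'-hexa-O-benzyl-epigallocatechin | Brc1c(OCc9ccccc9)cc(OCc9ccccc9)c2c1O[C@H](c1cc(OCc9ccccc9)c(OCc9ccccc9)c(OCc9ccccc9)c1)[C@H](OCc9ccccc9)C2 | intermediate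
9 | 8-lithio-3,5,7,3',4',5'-hexa-O-benzyl-epigallocatechin | [Li]c1c(OCc9ccccc9)cc(OCc9ccccc9)c2c1O[C@H](c1cc(OCc9ccccc9)c(OCc9ccccc9)c(OCc9ccccc9)c1)[C@H](OCc9ccccc9)C2 | intermediate (not isolated)
10 | 3,5,7,3',4',5'-hexa-O-benzyl-epigallocatechin-8-carbaldehyde | O=Cc1c(OCc9ccccc9)cc(OCc9ccccc9)c2c1O[C@H](c1cc(OCc9ccccc9)c(OCc9ccccc9)c(OCc9ccccc9)c1)[C@H](OCc9ccccc9)C2 | intermediate
11 | 3,4,5-tris(benzyloxy)benzaldehyde | O=Cc1cc(OCc2ccccc2)c(OCc2ccccc2)c(OCc2ccccc2)c1 | starting material
12 | 1,2,3-tris(benzyloxy)-5-ethynylbenzene | C#Cc1cc(OCc2ccccc2)c(OCc2ccccc2)c(OCc2ccccc2)c1 | intermediate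
13 | 2-[(Z)-2-[3,4,5-tris(benzyloxy)phenyl]ethenyl]-4,4,5,5-tetramethyl-1,3,2-dioxaborolane | CC1(C)OB(/C=C\c2cc(OCc9ccccc9)c(OCc9ccccc9)c(OCc9ccccc9)c2)OC1(C)C | intermediate
14 | phenylboronic acid | OB(O)c1ccccc1 | starting material
15 | 2-phenyl-4H-1,3,2-benzodioxaborin from 7 and 10: O1 is the phenol oxygen of 7, C4 (both epimers) carries C8 of the bottom unit, C5 and C7 carry benzyloxy, C6 bromine, C8 the top unit through its C4β | c1ccccc1B1OC(c2c(OCc9ccccc9)cc(OCc9ccccc9)c3c2O[C@H](c2cc(OCc9ccccc9)c(OCc9ccccc9)c(OCc9ccccc9)c2)[C@H](OCc9ccccc9)C3)c2c(OCc9ccccc9)c(Br)c(OCc9ccccc9)c([C@H]3c4c(OCc9ccccc9)cc(OCc9ccccc9)cc4O[C@H](c4cc(OCc9ccccc9)c(OCc9ccccc9)c(OCc9ccccc9)c4)[C@@H]3OCc9ccccc9)c2O1 | intermediate (not isolated)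
16 | (E)-o-quinone methide: 3,5-bis(benzyloxy)-4-bromocyclohexa-2,4-dien-1-one with the top unit (C4β) on C2 and, on C6, an exocyclic methylidene bearing C8 of the bottom unit anti to the carbonyl | O=C1/C(=C/c2c(OCc9ccccc9)cc(OCc9ccccc9)c3c2O[C@H](c2cc(OCc9ccccc9)c(OCc9ccccc9)c(OCc9ccccc9)c2)[C@H](OCc9ccccc9)C3)C(OCc9ccccc9)=C(Br)C(OCc9ccccc9)=C1[C@H]3c4c(OCc9ccccc9)cc(OCc9ccccc9)cc4O[C@H](c4cc(OCc9ccccc9)c(OCc9ccccc9)c(OCc9ccccc9)c4)[C@@H]3OCc9ccccc9 | intermediate (not isolated)
17 | hexa-O-benzyl-epigallocatechin-(4β→8)-[6-bromo-5,7,3',4',5'-penta-O-benzyl-3-deoxy-3α-(4,4,5,5-tetramethyl-1,3,2-dioxaborolan-2-yl)epigallocatechin]-(4β→8)-hexa-O-benzyl-epigallocatechin (middle unit: 2-aryl α, 3-boryl α, 4-aryl β) | CC1(C)OB(OC1(C)C)[C@@H]5[C@@H](c2c(OCc9ccccc9)cc(OCc9ccccc9)c3c2O[C@H](c2cc(OCc9ccccc9)c(OCc9ccccc9)c(OCc9ccccc9)c2)[C@H](OCc9ccccc9)C3)c2c(OCc9ccccc9)c(Br)c(OCc9ccccc9)c([C@H]3c4c(OCc9ccccc9)cc(OCc9ccccc9)cc4O[C@H](c4cc(OCc9ccccc9)c(OCc9ccccc9)c(OCc9ccccc9)c4)[C@@H]3OCc9ccccc9)c2O[C@@H]5c1cc(OCc9ccccc9)c(OCc9ccccc9)c(OCc9ccccc9)c1 | intermediate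
18 | hexa-O-benzyl-epigallocatechin-(4β→8)-[6-bromo-5,7,3',4',5'-penta-O-benzyl-epigallocatechin]-(4β→8)-hexa-O-benzyl-epigallocatechin (middle unit with free 3α-OH; 2,3-cis-3,4-trans) | O[C@@H]5[C@@H](c2c(OCc9ccccc9)cc(OCc9ccccc9)c3c2O[C@H](c2cc(OCc9ccccc9)c(OCc9ccccc9)c(OCc9ccccc9)c2)[C@H](OCc9ccccc9)C3)c2c(OCc9ccccc9)c(Br)c(OCc9ccccc9)c([C@H]3c4c(OCc9ccccc9)cc(OCc9ccccc9)cc4O[C@H](c4cc(OCc9ccccc9)c(OCc9ccccc9)c(OCc9ccccc9)c4)[C@@H]3OCc9ccccc9)c2O[C@@H]5c1cc(OCc9ccccc9)c(OCc9ccccc9)c(OCc9ccccc9)c1 | intermediate
19 | 3,4,5-tris(benzyloxy)benzoic acid | OC(=O)c1cc(OCc2ccccc2)c(OCc2ccccc2)c(OCc2ccccc2)c1 | starting material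
20 | 3-O-[3,4,5-tris(benzyloxy)benzoyl] ester of 18 (benzylated C6-bromo trimer gallate) | O=C(O[C@@H]1[C@@H](c2c(OCc9ccccc9)cc(OCc9ccccc9)c3c2O[C@H](c2cc(OCc9ccccc9)c(OCc9ccccc9)c(OCc9ccccc9)c2)[C@H](OCc9ccccc9)C3)c2c(OCc9ccccc9)c(Br)c(OCc9ccccc9)c([C@H]3c4c(OCc9ccccc9)cc(OCc9ccccc9)cc4O[C@H](c4cc(OCc9ccccc9)c(OCc9ccccc9)c(OCc9ccccc9)c4)[C@@H]3OCc9ccccc9)c2O[C@@H]1c1cc(OCc9ccccc9)c(OCc9ccccc9)c(OCc9ccccc9)c1)c1cc(OCc9ccccc9)c(OCc9ccccc9)c(OCc9ccccc9)c1 | intermediate
21 | epigallocatechin-(4β→8)-epigallocatechin 3-O-gallate-(4β→8)-epigallocatechin (CNP0278699.1) | O=C(O[C@@H]1[C@@H](c2c(O)cc(O)c3c2O[C@H](c2cc(O)c(O)c(O)c2)[C@H](O)C3)c2c(O)cc(O)c([C@H]3c4c(O)cc(O)cc4O[C@H](c4cc(O)c(O)c(O)c4)[C@@H]3O)c2O[C@@H]1c1cc(O)c(O)c(O)c1)c1cc(O)c(O)c(O)c1 | target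

## Step count and risks

Total: 13 steps. Longest linear sequence: 8 steps (steps 1, 2, 3, 5, 10, 11, 12, 13; 1 → 2 → 3 → 4 → 7 → 17 → 18 → 20 → 21).

Step 10 (key step). The most likely failure is that the crowded, strongly stabilised quinone methide adds the modest 2π partner too slowly. It would then be lost by Friedel–Crafts capture on another electron-rich ring, or the alkenyl group would migrate from boron to the methide carbon. Facial selectivity may also be low, because it rests on a conformational argument about a flexible neighbour. The fallback uses the known Lewis-acid chain assembly and sets out from 2, 3 and 4.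
- Oxidation of 2 at C4 with DDQ and 2-ethoxyethanol would give 4β-(2-ethoxyethoxy)-5,7,3',4',5'-penta-O-benzyl-epigallocatechin F1.
- TMSOTf-promoted coupling of F1 with an excess of 3 would give the 4β→8 dimer with a free 3-hydroxyl on its upper unit, F2.
- A second coupling, of F2 with electrophile 4 at C8 of its upper unit, would give the bromine-free trimer alcohol F3.
- Esterification with 19 as in step 12 would give the bromine-free gallate F4, and hydrogenolysis as in step 13 would return to the route at 21.

Step 9. The Z selectivity may erode, because the vinylidene pathway competes with ordinary syn-hydroboration and the product can isomerise on the catalyst; an electron-rich arylalkyne is not the best case. The fallback sets out from 11. Olefination with (iodomethyl)triphenylphosphonium iodide and NaN(SiMe3)2 at −78 °C (Stork–Zhao) would give (Z)-1,2,3-tris(benzyloxy)-5-(2-iodoethenyl)benzene F5. Iodine–lithium exchange with t-BuLi at −78 °C and trapping with 2-isopropoxy-4,4,5,5-tetramethyl-1,3,2-dioxaborolane, both with retention, would return to the route at 13.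

Step 4. Bromination may go ortho as well as para to the hydroxyl, or twice, since all three free carbons are activated by three oxygens. The fallback sets out from 5 and shields the ortho carbons for the time of the bromination. Silylation (i-Pr3SiCl, imidazole) would give [3,5-bis(benzyloxy)phenoxy]triisopropylsilane F6. NBS would then brominate the carbon between the two benzyloxy groups to give [3,5-bis(benzyloxy)-4-bromophenoxy]triisopropylsilane F7, and n-Bu4NF would return to the route at 6.

Step 11. Oxidation of the axial boronate, flanked by two aryl-bearing carbons, may be slow. The boron ate complex could then eliminate with O1 as leaving group and open the pyran, or boron could be lost by protonolysis. The fallback sets out from 17 and changes the boron species. KHF2 in aqueous methanol would give the potassium trifluoroborate F8, and KHSO5 (as the triple salt 2KHSO5·KHSO4·K2SO4) in aqueous acetone, a fast oxidation with retention, would return to the route at 18.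

Step 13. Cleavage of twenty ethers and one hindered aryl bromide may stop short and leave partly protected material. Hydrogen bromide released beside free phenols may also ionise an interflavan bond. The fallback sets out from 20 and separates the two reductions. Radical debromination (n-Bu3SnH, AIBN, PhMe, 80 °C) would give the bromine-free gallate F4, the compound through which the chain-assembly fallback for step 10 also passes, and hydrogenolysis without acetate, which then forms no acid, would return to the route at 21.

## Further compounds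

F1 | step 10 | 4β-(2-ethoxyethoxy)-5,7,3',4',5'-penta-O-benzyl-epigallocatechin (free 3-OH) | CCOCCO[C@H]3c4c(OCc9ccccc9)cc(OCc9ccccc9)cc4O[C@H](c4cc(OCc9ccccc9)c(OCc9ccccc9)c(OCc9ccccc9)c4)[C@@H]3O
F2 | step 10 | 5,7,3',4',5'-penta-O-benzyl-epigallocatechin-(4β→8)-hexa-O-benzyl-epigallocatechin (upper unit with free 3-OH) | O[C@@H]5[C@@H](c2c(OCc9ccccc9)cc(OCc9ccccc9)c3c2O[C@H](c2cc(OCc9ccccc9)c(OCc9ccccc9)c(OCc9ccccc9)c2)[C@H](OCc9ccccc9)C3)c2c(OCc9ccccc9)cc(OCc9ccccc9)cc2O[C@@H]5c1cc(OCc9ccccc9)c(OCc9ccccc9)c(OCc9ccccc9)c1
F3 | step 10 | bromine-free trimer alcohol (18 with H on C6 of the middle unit) | O[C@@H]5[C@@H](c2c(OCc9ccccc9)cc(OCc9ccccc9)c3c2O[C@H](c2cc(OCc9ccccc9)c(OCc9ccccc9)c(OCc9ccccc9)c2)[C@H](OCc9ccccc9)C3)c2c(OCc9ccccc9)cc(OCc9ccccc9)c([C@H]3c4c(OCc9ccccc9)cc(OCc9ccccc9)cc4O[C@H](c4cc(OCc9ccccc9)c(OCc9ccccc9)c(OCc9ccccc9)c4)[C@@H]3OCc9ccccc9)c2O[C@@H]5c1cc(OCc9ccccc9)c(OCc9ccccc9)c(OCc9ccccc9)c1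
F4 | step 13 | bromine-free gallate (20 with H on C6 of the middle unit; also the last intermediate of the chain-assembly fallback for step 10) | O=C(O[C@@H]1[C@@H](c2c(OCc9ccccc9)cc(OCc9ccccc9)c3c2O[C@H](c2cc(OCc9ccccc9)c(OCc9ccccc9)c(OCc9ccccc9)c2)[C@H](OCc9ccccc9)C3)c2c(OCc9ccccc9)cc(OCc9ccccc9)c([C@H]3c4c(OCc9ccccc9)cc(OCc9ccccc9)cc4O[C@H](c4cc(OCc9ccccc9)c(OCc9ccccc9)c(OCc9ccccc9)c4)[C@@H]3OCc9ccccc9)c2O[C@@H]1c1cc(OCc9ccccc9)c(OCc9ccccc9)c(OCc9ccccc9)c1)c1cc(OCc9ccccc9)c(OCc9ccccc9)c(OCc9ccccc9)c1
F5 | step 9 | (Z)-1,2,3-tris(benzyloxy)-5-(2-iodoethenyl)benzene | I/C=C\c1cc(OCc2ccccc2)c(OCc2ccccc2)c(OCc2ccccc2)c1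
F6 | step 4 | [3,5-bis(benzyloxy)phenoxy]triisopropylsilane | CC(C)[Si](Oc1cc(OCc2ccccc2)cc(OCc2ccccc2)c1)(C(C)C)C(C)C
F7 | step 4 | [3,5-bis(benzyloxy)-4-bromophenoxy]triisopropylsilane | CC(C)[Si](Oc1cc(OCc2ccccc2)c(Br)c(OCc2ccccc2)c1)(C(C)C)C(C)C
F8 | step 11 | potassium trifluoroborate corresponding to 17 (BF3K in place of the pinacolboryl group, same configuration) | [K+].F[B-](F)(F)[C@@H]5[C@@H](c2c(OCc9ccccc9)cc(OCc9ccccc9)c3c2O[C@H](c2cc(OCc9ccccc9)c(OCc9ccccc9)c(OCc9ccccc9)c2)[C@H](OCc9ccccc9)C3)c2c(OCc9ccccc9)c(Br)c(OCc9ccccc9)c([C@H]3c4c(OCc9ccccc9)cc(OCc9ccccc9)cc4O[C@H](c4cc(OCc9ccccc9)c(OCc9ccccc9)c(OCc9ccccc9)c4)[C@@H]3OCc9ccccc9)c2O[C@@H]5c1cc(OCc9ccccc9)c(OCc9ccccc9)c(OCc9ccccc9)c1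
A1 | alternative 1 | top-unit phenol with 2-hydroxy-4-benzyloxy-6-triisopropylsiloxyphenyl at C4β | Oc1cc(OCc9ccccc9)cc(O[Si](C(C)C)(C(C)C)C(C)C)c1[C@H]3c4c(OCc9ccccc9)cc(OCc9ccccc9)cc4O[C@H](c4cc(OCc9ccccc9)c(OCc9ccccc9)c(OCc9ccccc9)c4)[C@@H]3OCc9ccccc9
A2 | alternative 1 | 4β-[(triisopropylsiloxy)ethynyl]-3,5,7,3',4',5'-hexa-O-benzyl-epigallocatechin | CC(C)[Si](C(C)C)(C(C)C)OC#C[C@H]3c4c(OCc9ccccc9)cc(OCc9ccccc9)cc4O[C@H](c4cc(OCc9ccccc9)c(OCc9ccccc9)c(OCc9ccccc9)c4)[C@@H]3OCc9ccccc9
A3 | alternative 1 | 3-(benzyloxy)cyclobut-2-en-1-one | O=C1C=C(OCc2ccccc2)C1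
A4 | alternative 2 | benzylated trimer gallate with the bottom unit as its flavan-3-one | O=C(O[C@@H]1[C@@H](c2c(OCc9ccccc9)cc(OCc9ccccc9)c3c2O[C@H](c2cc(OCc9ccccc9)c(OCc9ccccc9)c(OCc9ccccc9)c2)C(=O)C3)c2c(OCc9ccccc9)cc(OCc9ccccc9)c([C@H]3c4c(OCc9ccccc9)cc(OCc9ccccc9)cc4O[C@H](c4cc(OCc9ccccc9)c(OCc9ccccc9)c(OCc9ccccc9)c4)[C@@H]3OCc9ccccc9)c2O[C@@H]1c1cc(OCc9ccccc9)c(OCc9ccccc9)c(OCc9ccccc9)c1)c1cc(OCc9ccccc9)c(OCc9ccccc9)c(OCc9ccccc9)c1
A5 | alternative 2 | benzylated top–middle gallate whose C4 carries a 2-hydroxy-4,6-bis(benzyloxy)phenyl ring bearing a 3-diazo-2-oxo-3-[3,4,5-tris(benzyloxy)phenyl]propyl chain on C3 | O=C(O[C@@H]1[C@@H](c2c(OCc9ccccc9)cc(OCc9ccccc9)c(CC(=O)C(=[N+]=[N-])c3cc(OCc9ccccc9)c(OCc9ccccc9)c(OCc9ccccc9)c3)c2O)c2c(OCc9ccccc9)cc(OCc9ccccc9)c([C@H]3c4c(OCc9ccccc9)cc(OCc9ccccc9)cc4O[C@H](c4cc(OCc9ccccc9)c(OCc9ccccc9)c(OCc9ccccc9)c4)[C@@H]3OCc9ccccc9)c2O[C@@H]1c1cc(OCc9ccccc9)c(OCc9ccccc9)c(OCc9ccccc9)c1)c1cc(OCc9ccccc9)c(OCc9ccccc9)c(OCc9ccccc9)c1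
A6 | alternative 3 | benzylated trimer with a tert-butyldimethylsilyl ether at C3 of the middle unit | CC(C)(C)[Si](C)(C)O[C@@H]1[C@@H](c2c(OCc9ccccc9)cc(OCc9ccccc9)c3c2O[C@H](c2cc(OCc9ccccc9)c(OCc9ccccc9)c(OCc9ccccc9)c2)[C@H](OCc9ccccc9)C3)c2c(OCc9ccccc9)cc(OCc9ccccc9)c([C@H]3c4c(OCc9ccccc9)cc(OCc9ccccc9)cc4O[C@H](c4cc(OCc9ccccc9)c(OCc9ccccc9)c(OCc9ccccc9)c4)[C@@H]3OCc9ccccc9)c2O[C@@H]1c1cc(OCc9ccccc9)c(OCc9ccccc9)c(OCc9ccccc9)c1
A7 | alternative 3 | middle–bottom dimer (3-O-silyl) whose C8 carries a 1-hydroxy-2-benzyloxy-3-[3,5-bis(benzyloxy)phenoxy]-3-[3,4,5-tris(benzyloxy)phenyl]propyl chain (carbinol epimers; C2 and C3 of the future top unit as in 1) | CC(C)(C)[Si](C)(C)O[C@@H]1[C@@H](c2c(OCc9ccccc9)cc(OCc9ccccc9)c3c2O[C@H](c2cc(OCc9ccccc9)c(OCc9ccccc9)c(OCc9ccccc9)c2)[C@H](OCc9ccccc9)C3)c2c(OCc9ccccc9)cc(OCc9ccccc9)c(C(O)[C@@H](OCc9ccccc9)[C@@H](c3cc(OCc9ccccc9)c(OCc9ccccc9)c(OCc9ccccc9)c3)Oc3cc(OCc9ccccc9)cc(OCc9ccccc9)c3)c2O[C@@H]1c1cc(OCc9ccccc9)c(OCc9ccccc9)c(OCc9ccccc9)c1
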